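Counted in mM of partner, the flask is a budget: each starting material taken through to over-reaction product costs two partner, and each second substrate costs one.

starting material 0.20 mM; second substrate 0.100 mM; partner 0.400 mM; free catalyst 0.40 µM; time 12 min

* at 12 min, what has stopped the reaction, if anything has (all of the starting material has reacted / it is still moving / no working catalyst is left / forward and back rates have come level / the partner has run out first)
* the target standing at 12 min, as a percentage of the starting material charged
* the over-reaction product standing at 12 min, as a percentage of the starting material charged

- the reaction counts as stopped when no species that holds the starting material changes by six tenths of a point or more over the second half of the time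
- run time (flask): 12 min

    partner + catalyst intermediate A → free catalyst + target (k1 = 81000 M⁻¹ s⁻¹)
    starting material + free catalyst ⇌ catalyst intermediate A (K2 = 8700 M⁻¹, k2 = 5.9 × 10⁵ M⁻¹ s⁻¹)
    second substrate + free catalyst ⇌ catalyst intermediate B (K3 = 4100 M⁻¹, k3 = 4.6 × 10⁵ M⁻¹ s⁻¹)
    partner + catalyst intermediate B → free catalyst + second product (k4 = 38000 M⁻¹ s⁻¹)
    partner + target → over-reaction product (k5 = 230 M⁻¹ s⁻¹)

The quantity to carry is the partner cover, the partner charged over the partner that complete reaction demands: 0.800. In this flask the cover is less than one, so the end state should be a flask short of partner, the limiting reagent.

How fast it gets there is a matter of rate. My own reckoning takes binding as balanced. Equilibrium constant times charge is 1.7 for starting material and 0.41 for second substrate, so catalyst intermediate A starts with 55.2% of the catalyst. The target-forming step then removes partner at a pseudo-first-order 0.0179 s⁻¹, a lifetime of 55.9 s. Falling partner slows this rate in direct proportion, which is already inside that constant. Falling substrates slow it further. Supposing, as an estimate, starting material down to 0.0200 mM and second substrate down to 0.0500 mM, the share drops to 12.6%, a slowing by 4.38, and the constant becomes 0.00409 s⁻¹. Even so, 12 min is longer than the slowed lifetime of 4.07 min, and by this estimate the one step, held at the slowed constant, leaves 5.26% of the partner present at the slowing. The call for this flask is therefore partner out first. The reckoning stops there and gives no yields.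

The forecast says the partner has run out first, with target 12% (8% to 17%) and over-reaction product 81% (72% to 88%), holding that “the uncatalysed over-reaction is also fast at these partner levels”.

The flask gives the partner has run out first, with 0.014% of the partner standing, target 11.5% and over-reaction product 82.0%.

The cover's shortfall of 0.100 mM reappears in this flask's end state as 0.0999 mM of unserved demand. Part of the reason starting material stays unreacted in this flask is the return of catalyst intermediate A to starting material + free catalyst, acting together with the binding of second substrate to free catalyst: the same run without that return lifts conversion of starting material from 93.5% to 100%, without that binding to 99.6%, and each removal turns the ending. In the neighbour charged with 0.050 mM of starting material, the cover is 2.00, which promises 50.0% of the partner to spare. That neighbour ends with 50.0% of its partner and over-reaction product at 100%.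

Its constants stand for no real mixture, and the outcome is calculated.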